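## The problem

Compound 26 is a homoisoflavonoid: a 4H-chromen-4-one in which benzene ring A is fused through C4a–C8a to pyranone ring C, with a 4-methoxybenzyl group on C3. It has no stereocenter, so nothing needs or offers stereocontrol and the whole difficulty is regiochemical. Ring A is hexasubstituted. Going round it, C4a carries the C4 carbonyl, C5 a methoxy group, C6 a methyl group, C7 a free hydroxyl, C8 a formyl group and C8a the ring oxygen O1. Three oxygens that must end in three different states (ring ether, methyl ether, free phenol) thus alternate with three carbon substituents, and a route from a trihydroxyarene would have to tell these oxygens apart and direct several substitutions. The sensitive parts are the salicylaldehyde unit (C7–OH/C8–CHO), which tolerates neither organometallic reagents nor oxidants; C2 of the chromone, a Michael acceptor open to ring cleavage by hard nucleophiles; and the C5 methyl ether, which lies peri to the carbonyl and is the first to be cleaved by strong Lewis acids. The alternating O/C pattern is what makes the key step possible: it is the pattern formed when a vinylketene (C7 with its oxygen, C6–Me, C5–OMe, C4a–H) is joined to a heterosubstituted alkyne (C8 with a masked formyl group, C8a with a silyloxy group), so that each oxygen arrives in a different form and C4a is left as the only C–H of ring A.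

## Retrosynthesis

The last operation should only uncover functional groups. The C8 aldehyde and the C7 hydroxyl of 26 are traced back to the diethyl acetal and the methoxymethyl ether of chromone 25; no skeletal bond is cut. Both masks fall to dilute aqueous acid in one step, whereas a free salicylaldehyde would not pass through the aryllithium and condensation chemistry that precedes. The forward step asks only that the chromone and the two methyl ethers tolerate warm dilute acid.

Ring C of 25 is opened at O1–C2 and C2–C3, which removes C2 as a one-carbon unit and leaves the 2-hydroxyaryl ketone 23, a dihydrochalcone. The neighbouring cuts, C3–C9 (benzylation of a preformed chromone) or O1–C8a (aryl ether formation), need an extra activating group on C3 or a leaving group on the crowded ring A. In 23 the benzyl group is simply the end of the acyl chain. The forward reaction is condensation of the ketone methylene with a formamide acetal to enaminone 24, which the C8a hydroxyl then closes. It needs that hydroxyl free while the C7 oxygen and the aldehyde stay masked, hence three masks of different lability.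

Phenol 23 comes from silyl ether 22 by fluoride, which touches neither the acetal nor the methoxymethyl ether. In 22 the C4–C4a bond is cut. C4a is the only ring A carbon without a substituent, so the site is not in question; the polarity is. An electrophilic acylation would need an acid that the acetal cannot survive, so the arene is made the nucleophile: aryllithium 21, from bromide 17, and Weinreb amide 20, which is one step from acid 18 through acyl imidazole 19. This cut divides the molecule into ring A and the complete side chain. It asks of the forward step that the lithium reagent be acylated faster than its ortho silyl group can migrate.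

Bromide 17 is derived from 16 by electrophilic bromination at the single free position, and 16 from phenol 15 by etherification of the C7 hydroxyl. These two steps add no carbon. They complete the set of three differently masked oxygens and turn the lone C–H into a handle.

Phenol 15 carries every ring A substituent of 26. It is cut at C7–C8 and C4a–C8a into cyclobutenone 6 and silyl ynol ether 10. In the forward sense 6 opens to vinylketene 11, adds 10 to give cyclobutenone 12, and this opens to dienylketene 13, which closes through C6–C7 to dienone 14 and tautomerises. Against the obvious neighbour, substitution chemistry on a trihydroxytoluene core, this cut leaves nothing to differentiate afterwards: the ketene carbon becomes the free C7 phenol, the alkyne delivers C8 with its acetal and C8a with a silyl ether, and 6 brings C4a–H, C5–OMe and C6–Me. A hexasubstituted benzene is reduced to a four-carbon and a three-carbon piece with one regiochemical question, the orientation of the ketene–alkyne union, which the polarity of the partners answers.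

Cyclobutenone 6 is cut across the ring into methylketene 5, generated from acid chloride 4, and methoxyethyne 3. The [2+2] union of an aldoketene with an ynol ether places the alkoxy group on C3 and the ketene substituent on C4 directly. Bringing the methoxy group in with the alkyne avoids a later ether exchange on the strained ring, during which the double bond could move toward the methyl-bearing carbon. Ynol ether 3 is obtained from chloroacetal 1 by double elimination through its sodium salt 2.

Ynol ether 10 is traced to terminal alkyne 7: deprotonation gives acetylide 8, electrophilic oxygenation gives ynolate 9, and O-silylation with a bulky silyl group gives 10. Alkyne 7 already holds C8a, C8 and the formyl carbon at the right oxidation level, so only the oxygen has to be added.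

## Roads not taken

Alternative 1: Ring A would be built last by a Diels–Alder reaction on a finished ring C. The cut is at C4a–C5 and C8–C8a. Sulfonylpyranone A1, which already carries the 4-methoxybenzyl group, is the dienophile through its sulfonyl-activated C=C bond, and the silyloxy ketene acetal diene A2 supplies C5 to C8. The nucleophilic methylene terminus of A2 should bond to the β-carbon of the pyranone (C8a). Loss of the sulfinate, of one methoxy group and of the silyl group should then aromatise the adduct to chromone A3, in which 5-OMe and 7-OH are already told apart.
- Merits: ring C and the side chain need no further work, and only C8, the single position ortho to the free phenol, is left to formylate. The sequence after the ring-forming step is clearly shorter than in the chosen plan.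
- Weak points: a 4-pyranone is a vinylogous ester with some aromatic character and a reluctant dienophile even with a sulfonyl group. A1, with different substituents on C3 and C5, is not simple to make. A2 is hindered and hydrolytically fragile, and its C-methyl group and fully substituted acetal terminus favour open-chain Michael-type adducts over cycloaddition. The final formylation is an electrophilic substitution on a ring deactivated by the chromone carbonyl, in the presence of an electron-rich anisole ring.
- Comparison: the chosen plan concedes the longer end game. It sets against it partners of matched polarity that are known to combine, and a formyl carbon that is part of the annulation and not a late substitution.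

Alternative 2: Ring C and the C3 side chain would appear together. The cut is at O1–C2 and C3–C9 (C9 being the benzylic carbon). Ynone A4 has the 4-methoxybenzyl group as an ether on the C8a oxygen. PtCl2 activates the terminal alkyne, the ether oxygen attacks the alkyne terminus in a 6-endo sense, and the benzyl group shifts from the oxonium ion to the metal-bearing C3 to give chromone A5.
- Merits: if it ran as drawn this would be the most economical ring C construction of all, one catalytic step in place of the acylation, desilylation and condensation of the chosen plan, and the protecting group would end in the skeleton.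
- Weak points: the oxygen-to-carbon benzyl shift is established for five-membered closures of aryl alkynes, not for the 6-endo closure of an aryl ynone, where the metal-bearing carbon is α to a carbonyl and less nucleophilic. The 4-methoxybenzyl cation is stable enough to escape, and C8 of ring A, flanked by two oxygens, is an excellent trap for it; protodemetalation to a 3-unsubstituted chromone is the other leak. A4 also demands a ring A whose three oxygens already carry three different groups, two of them flanking the acyl group and differing only in their second neighbour, and C8 must still be formylated at the end.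
- Comparison: the chosen plan has the less elegant ring C but solves the oxygen problem by construction, where this route moves it to the start.

Alternative 3: This is the polyketide-like route. The cut is at C5–C6. Pyranone A6 has an ester on the future C4a and a 2-oxobutyl chain on the future C8a. Base forms the enolate at the chain methylene next to the methyl group (C6), which attacks the ester carbon (C5), and the new ring enolises to the 5,7-dihydroxy-6-methyl chromone A7.
- Merits: the closure is a six-membered Claisen-type condensation driven by aromatisation and is probably the most reliable of the four ring-forming steps considered. Ring C and the side chain are again in place beforehand.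
- Weak points: A7 has two free phenols, and the one that must become the methyl ether (C5–OH) is hydrogen-bonded to the C4 carbonyl and the less reactive of the two. Protection of C7–OH, methylation and deprotection are therefore needed before C8 can be formylated. A6 is a pyranone with three different substituents that must be assembled and cyclised without the base-induced ring opening to which 4-pyranones are prone, and the more acidic side-chain methylene next to the ring (C8) competes for the base.
- Comparison: the chosen plan is less secure in its ring-forming step. It delivers C5–OMe, C7–OH and the C8 formyl carbon in their final relationship and spends its later steps on ring C only.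

Key step: step 4

Assumption: methoxyethyne is treated as a reagent that has to be made (step 1), and the masked formyl group is carried as the diethyl acetal because 3,3-diethoxyprop-1-yne is the readily purchased form of the three-carbon alkyne.

## Route

Step 1
Reactants: 1 2-chloro-1,1-dimethoxyethane (chloroacetaldehyde dimethyl acetal)
Product: 3 methoxyethyne, via sodium methoxyethynide 2 (not isolated)
Conditions: NaNH2 (3 equiv), liq. NH3, −33 °C; evaporate NH3; cold satd aq. NaCl, −20 °C; distil into a cold trap
Reagents that add atoms: none
Why: Double 1,2-elimination (methanol, then HCl) with NaNH2 gives the alkynyl ether, held as its sodium acetylide until the quench; this is the standard preparation of alkoxyacetylenes from haloacetaldehyde acetals.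

Step 2
Reactants: 4 propanoyl chloride; 3 methoxyethyne
Product: 6 3-methoxy-4-methylcyclobut-2-en-1-one (racemic), via methylketene 5 (not isolated)
Conditions: Et3N (slow addition), 3 (2 equiv), Et2O, 0 → 20 °C, sealed vessel
Reagents that add atoms: none
Why: Dehydrochlorination gives methylketene, which undergoes ketene–ynol ether [2+2] cycloaddition; the nucleophilic CH terminus of 3 bonds to the ketene carbonyl carbon, so the methoxy carbon becomes C3 next to the methyl-bearing C4. Slow addition of base into excess alkyne should keep ketene dimerisation down.

Step 3
Reactants: 7 3,3-diethoxyprop-1-yne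
Product: 10 [(3,3-diethoxyprop-1-yn-1-yl)oxy]tri(propan-2-yl)silane, via lithium acetylide 8 (not isolated), via lithium ynolate 9 (not isolated)
Conditions: LiN(SiMe3)2, THF, −78 °C; t-BuOOLi (from t-BuOOH and LiN(SiMe3)2), −78 → 0 °C; i-Pr3SiOTf, −78 → 0 °C
Reagents that add atoms: tert-butyl hydroperoxide, CC(C)(C)OO; tri(propan-2-yl)silyl trifluoromethanesulfonate, CC(C)[Si](OS(=O)(=O)C(F)(F)F)(C(C)C)C(C)C
Why: Electrophilic oxygenation of the lithium acetylide by lithium tert-butyl peroxide gives the ynolate, which the bulky silyl triflate silylates on oxygen; this is the standard route from terminal alkynes to triisopropylsilyl ynol ethers, and the acetal is inert to the basic medium.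

Step 4
Reactants: 6 3-methoxy-4-methylcyclobut-2-en-1-one; 10 [(3,3-diethoxyprop-1-yn-1-yl)oxy]tri(propan-2-yl)silane
Product: 15 2-(diethoxymethyl)-5-methoxy-6-methyl-3-{[tri(propan-2-yl)silyl]oxy}phenol, via vinylketene 11 (not isolated), via vinylcyclobutenone 12 (not isolated), via dienylketene 13 (not isolated), via cyclohexadienone 14 (not isolated)
Conditions: 6 (1.5 equiv), PhMe, 80 → 110 °C, sealed tube
Reagents that add atoms: none
Why: On heating, 6 should undergo reversible four-electron conrotatory opening (methyl outward) to vinylketene 11, whose ketene C=C bond adds alkyne 10 in a [2+2] cycloaddition to give 12, and 12 opens again to dienylketene 13. Six-electron disrotatory electrocyclisation of 13 between the ketene carbon and the propenyl terminus (the C6–C7 bond) closes six-membered ring A as dienone 14, and tautomerisation gives phenol 15. This is the cyclobutenone–siloxyalkyne benzannulation (Danheiser benzannulation), whose closest precedent is the preparation of resorcinol monosilyl ethers from cyclobutenones and silyl ynol ethers. The new bonds are C7–C8 and C4a–C8a: the ketene carbon becomes C7–OH, the alkyne carbons become C8 (acetal) and C8a (silyl ether), and 6 supplies C4a–H, C5–OMe and C6–Me. The selectivity needed is the orientation of the [2+2] step, and it is secured by polarity: the alkyne carbon remote from the silyloxy group is the nucleophilic end and the ketene carbonyl carbon the electrophilic one, so the silyloxy carbon ends meta and the acetal carbon ortho to the new hydroxyl. No stereocenter remains, since those of 12 and 14 are lost on aromatisation. The neutral, reagent-free conditions should spare the acetal and the silyl ether, and the excess of 6 allows for ketene lost to side reactions.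

Step 5
Reactants: 15 2-(diethoxymethyl)-5-methoxy-6-methyl-3-{[tri(propan-2-yl)silyl]oxy}phenol
Product: 16 {[2-(diethoxymethyl)-5-methoxy-3-(methoxymethoxy)-4-methylphenyl]oxy}tri(propan-2-yl)silane
Conditions: NaH, MOMCl, DMF, 0 °C (crude 15 used directly)
Reagents that add atoms: chloromethyl methyl ether, COCCl
Why: Williamson etherification of the sodium phenoxide, which works on phenols with two ortho substituents. It removes the acidic hydroxyl next to the acetal and gives a C7 mask that is stable to base, organolithium and fluoride but is cleaved by the same acid as the acetal.

Step 6
Reactants: 16 {[2-(diethoxymethyl)-5-methoxy-3-(methoxymethoxy)-4-methylphenyl]oxy}tri(propan-2-yl)silane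
Product: 17 {[2-bromo-6-(diethoxymethyl)-3-methoxy-5-(methoxymethoxy)-4-methylphenyl]oxy}tri(propan-2-yl)silane
Conditions: NBS, NaHCO3, MeCN, 0 °C, dark
Reagents that add atoms: N-bromosuccinimide, O=C1CCC(=O)N1Br
Why: Electrophilic aromatic bromination at the only unsubstituted ring position, which is ortho or para to all three oxygen donors; the buffered, acid-free medium protects the acetal and the methoxymethyl ether.

Step 7
Reactants: 18 3-(4-methoxyphenyl)propanoic acid
Product: 20 N-methoxy-3-(4-methoxyphenyl)-N-methylpropanamide, via acyl imidazole 19 (not isolated)
Conditions: CDI, CH2Cl2, 20 °C; then MeNH(OMe)·HCl, 20 °C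
Reagents that add atoms: N,O-dimethylhydroxylamine hydrochloride, CNOC.Cl
Why: Standard Weinreb amide formation: the acid is activated as its acyl imidazole and then undergoes aminolysis by the hydroxylamine.

Step 8
Reactants: 17 {[2-bromo-6-(diethoxymethyl)-3-methoxy-5-(methoxymethoxy)-4-methylphenyl]oxy}tri(propan-2-yl)silane; 20 N-methoxy-3-(4-methoxyphenyl)-N-methylpropanamide
Product: 22 1-[3-(diethoxymethyl)-6-methoxy-4-(methoxymethoxy)-5-methyl-2-{[tri(propan-2-yl)silyl]oxy}phenyl]-3-(4-methoxyphenyl)propan-1-one, via aryllithium 21 (not isolated)
Conditions: n-BuLi, THF, −78 °C; then 20, −78 → −20 °C; aq. NH4Cl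
Reagents that add atoms: none
Why: Bromine–lithium exchange is fast at −78 °C, and the aryllithium adds to the Weinreb amide to give a chelated tetrahedral adduct that releases the ketone only on work-up (Weinreb ketone synthesis). The low temperature should hold back oxygen-to-carbon silyl migration, and the acetal and both ether masks are inert to the organolithium.

Step 9
Reactants: 22 1-[3-(diethoxymethyl)-6-methoxy-4-(methoxymethoxy)-5-methyl-2-{[tri(propan-2-yl)silyl]oxy}phenyl]-3-(4-methoxyphenyl)propan-1-one
Product: 23 1-[3-(diethoxymethyl)-2-hydroxy-6-methoxy-4-(methoxymethoxy)-5-methylphenyl]-3-(4-methoxyphenyl)propan-1-one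
Conditions: Bu4NF, THF, 0 °C; aq. NH4Cl
Reagents that add atoms: none
Why: Fluoride cleavage of an aryl silyl ether, made easier by the ortho acyl group; it is orthogonal to the acid-labile acetal and methoxymethyl ether, so only the C8a hydroxyl is set free.

Step 10
Reactants: 23 1-[3-(diethoxymethyl)-2-hydroxy-6-methoxy-4-(methoxymethoxy)-5-methylphenyl]-3-(4-methoxyphenyl)propan-1-one
Product: 25 8-(diethoxymethyl)-5-methoxy-7-(methoxymethoxy)-3-[(4-methoxyphenyl)methyl]-6-methyl-4H-chromen-4-one, via enaminone 24 (not isolated)
Conditions: Me2NCH(OMe)2, PhMe, 100 °C
Reagents that add atoms: N,N-dimethylformamide dimethyl acetal, COC(OC)N(C)C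
Why: Condensation of the ketone methylene with the formamide acetal gives the enaminone, and addition of the neighbouring phenol to its β-carbon with loss of the amine closes ring C. This is the standard conversion of 2-hydroxyaryl dihydrochalcones into 3-benzylchromones, and the basic conditions leave the acetal and the methoxymethyl ether intact.

Step 11
Reactants: 25 8-(diethoxymethyl)-5-methoxy-7-(methoxymethoxy)-3-[(4-methoxyphenyl)methyl]-6-methyl-4H-chromen-4-one
Product: 26 7-hydroxy-5-methoxy-3-[(4-methoxyphenyl)methyl]-6-methyl-4-oxo-4H-chromene-8-carbaldehyde
Conditions: 2 M aq. HCl, THF, 50 °C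
Reagents that add atoms: water, O
Why: Acid hydrolysis removes the diethyl acetal and the methoxymethyl ether in one operation; the chromone and both methyl ethers are stable to dilute acid, and the product is stabilised by the hydrogen bond between C7–OH and the C8 aldehyde.

## Compound list

1 | 2-chloro-1,1-dimethoxyethane | COC(CCl)OC | starting material
2 | sodium methoxyethynide | [Na+].[C-]#COC | intermediate (not isolated)
3 | methoxyethyne | COC#C | intermediate
4 | propanoyl chloride | CCC(=O)Cl | starting material
5 | methylketene (prop-1-en-1-one) | CC=C=O | intermediate (not isolated)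
6 | 3-methoxy-4-methylcyclobut-2-en-1-one (racemic) | COC1=CC(=O)C1C | intermediate
7 | 3,3-diethoxyprop-1-yne | CCOC(OCC)C#C | starting material
8 | lithium 3,3-diethoxyprop-1-yn-1-ide | [Li+].[C-]#CC(OCC)OCC | intermediate (not isolated)
9 | lithium 3,3-diethoxyprop-1-yn-1-olate | [Li+].[O-]C#CC(OCC)OCC | intermediate (not isolated)
10 | [(3,3-diethoxyprop-1-yn-1-yl)oxy]tri(propan-2-yl)silane | CCOC(OCC)C#CO[Si](C(C)C)(C(C)C)C(C)C | intermediate
11 | (3Z)-3-methoxypenta-1,3-dien-1-one | O=C=C/C(OC)=C/C | intermediate (not isolated)
12 | 2-(diethoxymethyl)-4-[(1Z)-1-methoxyprop-1-en-1-yl]-3-{[tri(propan-2-yl)silyl]oxy}cyclobut-2-en-1-one (racemic) | CCOC(OCC)C1=C(O[Si](C(C)C)(C(C)C)C(C)C)C(/C(OC)=C/C)C1=O | intermediate (not isolated)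
13 | (3E,5Z)-2-(diethoxymethyl)-5-methoxy-3-{[tri(propan-2-yl)silyl]oxy}hepta-1,3,5-trien-1-one | O=C=C(C(OCC)OCC)/C(O[Si](C(C)C)(C(C)C)C(C)C)=C\C(OC)=C\C | intermediate (not isolated)
14 | 2-(diethoxymethyl)-5-methoxy-6-methyl-3-{[tri(propan-2-yl)silyl]oxy}cyclohexa-2,4-dien-1-one (racemic) | CCOC(OCC)C1=C(O[Si](C(C)C)(C(C)C)C(C)C)C=C(OC)C(C)C1=O | intermediate (not isolated)
15 | 2-(diethoxymethyl)-5-methoxy-6-methyl-3-{[tri(propan-2-yl)silyl]oxy}phenol | CCOC(OCC)c1c(O)c(C)c(OC)cc1O[Si](C(C)C)(C(C)C)C(C)C | intermediate
16 | {[2-(diethoxymethyl)-5-methoxy-3-(methoxymethoxy)-4-methylphenyl]oxy}tri(propan-2-yl)silane | CCOC(OCC)c1c(OCOC)c(C)c(OC)cc1O[Si](C(C)C)(C(C)C)C(C)C | intermediate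
17 | {[2-bromo-6-(diethoxymethyl)-3-methoxy-5-(methoxymethoxy)-4-methylphenyl]oxy}tri(propan-2-yl)silane | CCOC(OCC)c1c(OCOC)c(C)c(OC)c(Br)c1O[Si](C(C)C)(C(C)C)C(C)C | intermediate
18 | 3-(4-methoxyphenyl)propanoic acid | COc1ccc(CCC(=O)O)cc1 | starting material
19 | 1-(1H-imidazol-1-yl)-3-(4-methoxyphenyl)propan-1-one | COc1ccc(CCC(=O)n2ccnc2)cc1 | intermediate (not isolated)
20 | N-methoxy-3-(4-methoxyphenyl)-N-methylpropanamide | COc1ccc(CCC(=O)N(C)OC)cc1 | intermediate
21 | [3-(diethoxymethyl)-6-methoxy-4-(methoxymethoxy)-5-methyl-2-{[tri(propan-2-yl)silyl]oxy}phenyl]lithium | [Li]c1c(OC)c(C)c(OCOC)c(C(OCC)OCC)c1O[Si](C(C)C)(C(C)C)C(C)C | intermediate (not isolated)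
22 | 1-[3-(diethoxymethyl)-6-methoxy-4-(methoxymethoxy)-5-methyl-2-{[tri(propan-2-yl)silyl]oxy}phenyl]-3-(4-methoxyphenyl)propan-1-one | COc1ccc(CCC(=O)c2c(OC)c(C)c(OCOC)c(C(OCC)OCC)c2O[Si](C(C)C)(C(C)C)C(C)C)cc1 | intermediate
23 | 1-[3-(diethoxymethyl)-2-hydroxy-6-methoxy-4-(methoxymethoxy)-5-methylphenyl]-3-(4-methoxyphenyl)propan-1-one | COc1ccc(CCC(=O)c2c(OC)c(C)c(OCOC)c(C(OCC)OCC)c2O)cc1 | intermediate
24 | (2E)-1-[3-(diethoxymethyl)-2-hydroxy-6-methoxy-4-(methoxymethoxy)-5-methylphenyl]-3-(dimethylamino)-2-[(4-methoxyphenyl)methyl]prop-2-en-1-one | COc1ccc(C/C(=C\N(C)C)C(=O)c2c(OC)c(C)c(OCOC)c(C(OCC)OCC)c2O)cc1 | intermediate (not isolated)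
25 | 8-(diethoxymethyl)-5-methoxy-7-(methoxymethoxy)-3-[(4-methoxyphenyl)methyl]-6-methyl-4H-chromen-4-one | COc1ccc(Cc2coc3c(C(OCC)OCC)c(OCOC)c(C)c(OC)c3c2=O)cc1 | intermediate
26 | 7-hydroxy-5-methoxy-3-[(4-methoxyphenyl)methyl]-6-methyl-4-oxo-4H-chromene-8-carbaldehyde | COc1ccc(Cc2coc3c(C=O)c(O)c(C)c(OC)c3c2=O)cc1 | target

## Step count and least certain steps

Total: 11 steps. Longest linear sequence: 9 steps (1, 2, 4, 5, 6, 8, 9, 10, 11); steps 3 and 7 are side branches.

Step 4 (key step). The vinylogous-ester resonance of 6 should slow its electrocyclic opening. The temperature needed to form the vinylketene may then approach that at which the silyl ynol ether isomerises by an oxygen-to-carbon silyl shift and the acetal next to the new phenol ionises. Ketene dimerisation and O-acylation of the product phenol by the ketene are further drains. The fallback keeps alkyne 10 and changes the source of the ketene, so that no cyclobutenone has to be opened. Methyl 3-oxopentanoate F1 (purchased) would be converted with trimethyl orthoformate and catalytic acid into methyl (2E)-3-methoxypent-2-enoate F2, saponified with LiOH to (2E)-3-methoxypent-2-enoic acid F3, and turned with oxalyl chloride into (2E)-3-methoxypent-2-enoyl chloride F4. 1,4-Dehydrochlorination of F4 with Et3N in the presence of 10 at 0–20 °C, the classical generation of vinylketenes from unsaturated acid chlorides, should give ketene 11 without heating. The geometry of its propenyl double bond need not be controlled, because it disappears when ring A aromatises. Trapping by 10 gives 12, and gentle warming completes the sequence. The fallback sets out from 10 and comes back to the route at 11, and so at 15.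

Step 2. Dimerisation of the aldoketene and evaporative loss of the low-boiling ynol ether compete with the [2+2] step. The fallback sets out from 4 and uses ethoxyethyne F5 (purchased, higher boiling, usable in large excess) to give 3-ethoxy-4-methylcyclobut-2-en-1-one F6. Alkoxy exchange in methanol with a catalytic acid, by addition–elimination at C3 of the vinylogous ester, then gives 6, where the fallback rejoins the route; step 1 becomes unnecessary. The exchange must be kept short and cold, because prolonged acid can move the ring double bond toward the methyl-bearing carbon. That is why the direct route through 3 is preferred.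

Step 8. Oxygen-to-carbon silyl migration in the ortho-lithiated silyl ether (retro-Brook rearrangement) and proton transfer from the α-methylene of the amide to the hindered aryllithium would both consume 21 without acylation. The fallback sets out from 17 and 20. Amide 20 would be reduced with LiAlH4 at −78 °C to 3-(4-methoxyphenyl)propanal F7. Aryllithium 21, generated from 17 as before, should add to F7 within minutes at −78 °C to give the secondary alcohol 1-[3-(diethoxymethyl)-6-methoxy-4-(methoxymethoxy)-5-methyl-2-{[tri(propan-2-yl)silyl]oxy}phenyl]-3-(4-methoxyphenyl)propan-1-ol F8 (racemic). Oxidation with Dess–Martin periodinane buffered by NaHCO3 returns to the route at 22.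

Step 10. O-Methylation of the phenol by the formamide acetal, or stalling at enaminone 24 because the phenol is hindered and chelated to the ketone, would lower the return of ring C. The fallback sets out from 23. Claisen-type formylation with NaH and ethyl formate should give, after cyclisation of the formyl ketone, the hemiacetal 8-(diethoxymethyl)-2-hydroxy-5-methoxy-7-(methoxymethoxy)-3-[(4-methoxyphenyl)methyl]-6-methyl-2,3-dihydro-4H-chromen-4-one F9 (mixture of diastereomers). Warm aqueous HCl in THF then dehydrates it and removes the acetal and the methoxymethyl ether in the same operation. This fallback bypasses 25 and comes back to the route at 26.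

## Further compounds

F1 | step 4 | methyl 3-oxopentanoate (purchased) | CCC(=O)CC(=O)OC
F2 | step 4 | methyl (2E)-3-methoxypent-2-enoate | CC/C(OC)=C\C(=O)OC
F3 | step 4 | (2E)-3-methoxypent-2-enoic acid | CC/C(OC)=C\C(=O)O
F4 | step 4 | (2E)-3-methoxypent-2-enoyl chloride | CC/C(OC)=C\C(=O)Cl
F5 | step 2 | ethoxyethyne (purchased) | CCOC#C
F6 | step 2 | 3-ethoxy-4-methylcyclobut-2-en-1-one (racemic) | CCOC1=CC(=O)C1C
F7 | step 8 | 3-(4-methoxyphenyl)propanal | COc1ccc(CCC=O)cc1
F8 | step 8 | 1-[3-(diethoxymethyl)-6-methoxy-4-(methoxymethoxy)-5-methyl-2-{[tri(propan-2-yl)silyl]oxy}phenyl]-3-(4-methoxyphenyl)propan-1-ol (racemic) | COc1ccc(CCC(O)c2c(OC)c(C)c(OCOC)c(C(OCC)OCC)c2O[Si](C(C)C)(C(C)C)C(C)C)cc1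
F9 | step 10 | 8-(diethoxymethyl)-2-hydroxy-5-methoxy-7-(methoxymethoxy)-3-[(4-methoxyphenyl)methyl]-6-methyl-2,3-dihydro-4H-chromen-4-one (mixture of diastereomers) | COc1ccc(CC2C(O)Oc3c(C(OCC)OCC)c(OCOC)c(C)c(OC)c3C2=O)cc1
A1 | alternative 1 | 3-(benzenesulfonyl)-5-[(4-methoxyphenyl)methyl]-4H-pyran-4-one | COc1ccc(Cc2cocc(S(=O)(=O)c3ccccc3)c2=O)cc1
A2 | alternative 1 | [(4,4-dimethoxy-3-methylbuta-1,3-dien-2-yl)oxy]trimethylsilane | C=C(O[Si](C)(C)C)C(C)=C(OC)OC
A3 | alternative 1 | 7-hydroxy-5-methoxy-3-[(4-methoxyphenyl)methyl]-6-methyl-4H-chromen-4-one | COc1ccc(Cc2coc3cc(O)c(C)c(OC)c3c2=O)cc1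
A4 | alternative 2 | 1-{2-methoxy-6-[(4-methoxyphenyl)methoxy]-3-methyl-4-{[tri(propan-2-yl)silyl]oxy}phenyl}prop-2-yn-1-one | C#CC(=O)c1c(OC)c(C)c(O[Si](C(C)C)(C(C)C)C(C)C)cc1OCc1ccc(OC)cc1
A5 | alternative 2 | 5-methoxy-3-[(4-methoxyphenyl)methyl]-6-methyl-7-{[tri(propan-2-yl)silyl]oxy}-4H-chromen-4-one | COc1ccc(Cc2coc3cc(O[Si](C(C)C)(C(C)C)C(C)C)c(C)c(OC)c3c2=O)cc1
A6 | alternative 3 | methyl 5-[(4-methoxyphenyl)methyl]-4-oxo-2-(2-oxobutyl)-4H-pyran-3-carboxylate | CCC(=O)Cc1occ(Cc2ccc(OC)cc2)c(=O)c1C(=O)OC
A7 | alternative 3 | 5,7-dihydroxy-3-[(4-methoxyphenyl)methyl]-6-methyl-4H-chromen-4-one | COc1ccc(Cc2coc3cc(O)c(C)c(O)c3c2=O)cc1
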